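Start with one division. In the gamma run, at the temperature of both new flasks, the highest reading of Q, 13.7 % at 20.0 min, divided by the 0.73 equiv of G charged gives 0.188 mol of Q per mol of G charged. Call this the yield on G; it is a reading and carries the scatter of 1 percentage point.

the same everywhere: E 0.57 M
- epsilon: G 0.46 equiv; L 1 equiv; temperature 10 °C; run made earlier
- gamma: G 0.73 equiv; L 1 equiv; temperature 25 °C; run made earlier
- eta: G 1 equiv; L 1 equiv; temperature 10 °C; run made earlier
- Tuesday's: G 1.20 equiv; L 1.00 equiv; temperature 25 °C; time 2.0 h
- Thursday's: G 0.400 equiv; L 1.00 equiv; temperature 25 °C; time 0.50 h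

- epsilon (time / min: Q / %): 30.0: 6.0; 60.0: 9.7; 120: 11.4
- gamma (time / min: Q / %): 8.00: 8.8; 20.0: 13.7; 40.0: 12.9; 60.0: 12.1
- eta (time / min: Q / %): 15.0: 9.4; 40.0: 15.5; 80.0: 20.8; 120: 20.4

(each reading ± 1 percentage point)

- the analysis behind the earlier runs scatters by 1 percentage point, standard deviation

- which of the two ends with the higher amount of Q, in percent of the E charged ("neither" if they lie within 2 percentage points) (Tuesday's / Thursday's / neither)
- Q at the end, in percent of the E charged, Tuesday's
- Q at the end, in percent of the E charged, Thursday's

Two chemists read these runs differently. The first counts G. At 10 °C, twice the G gave 1.82 times the highest reading of Q, so she multiplies by the yield on G: 7.51 % for Thursday's flask, and a top of 22.5 % for Tuesday's flask before any fall.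

The second counts the clock. The gamma run lost 1.6 points in the 40.0 min after its highest reading, so he takes Thursday's flask from the gamma readings on either side of its stopping time, about 13.3 %. He runs the same fall on to the end of Tuesday's flask and gets 9.70 %, which puts Thursday's higher.

The forecast takes the first side: “The final Q tracks the G charge, not the time.” It gives 16 % for Tuesday's flask (range 13 % to 20 %), 8 % for Thursday's (range 6.5 % to 10 %), and names Tuesday's as higher. My own reckoning differs on Tuesday's flask. Taking the gamma fall unscaled off the top for 100 min, I get 18.5 %.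

The flask gives 18.3 % for Tuesday's and 7.32 % for Thursday's, so Tuesday's ends higher by 11 points; the forecast's choice stands and both results lie inside its ranges. The clock keeps a place in Thursday's flask, which, left ten times as long, holds 5.97 %. Per G charged, Thursday's flask ended at 0.183 against the carried 0.188, while Tuesday's flask, stopped at 120 min, ended at 0.153.

    E + G ⇌ Q (K = 0.540 M⁻¹, k = 0.0460 M⁻¹ min⁻¹, Ea = 67.0 kJ mol⁻¹, ΔH = −22.0 kJ mol⁻¹)
    L + G → J (k = 0.0280 M⁻¹ min⁻¹, Ea = 65.0 kJ mol⁻¹)
    2 L → Z (k = 0.0780 M⁻¹ min⁻¹, Ea = 65.0 kJ mol⁻¹)
    (constants at 25 °C)

A neighbour of Thursday's flask charged with 0.600 equiv of L keeps the same G, so the yield on G gives 7.51 % again. The computed flask holds 7.65 %.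

All runs stem from a simulated flask from invented constants; noise was put on by code.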